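## The problem

The target is an unsymmetrical dehydrodimer of two 3-hydroxy-3,4-dibenzylbutyrolactones, both (3R,4R). Lactone 1 carries guaiacyl ring A on its C4 methylene and ring B on its C3 methylene. Lactone 2 carries ring C on its C4 methylene and guaiacyl ring D on its C3 methylene. C5 of ring B is bonded to C5 of ring C, ortho to a phenolic hydroxyl on each side, so the core is a 2,2'-dihydroxy-3,3'-dimethoxybiphenyl. Because a C3-benzyl arene is joined to a C4-benzyl arene, no symmetry relates the halves.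

Each lactone has a quaternary carbinol C3 next to C4, with the benzyl groups trans and the hydroxyl cis to the C4 substituent. Within one lactone the first centre can direct the second, but the two pairs are insulated from each other by the biaryl, so absolute configuration has to be brought in twice.

The four electron-rich phenols, two of them forming a 2,2'-biphenol, are sensitive to oxidants. The tertiary α-hydroxy lactones open with base and can dehydrate under strong acid. C3 is quaternary and C4–H is not acidic, so base cannot enolise or epimerise either lactone.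

The feature that invites a ring-forming solution is the substitution of ring C: C4–OH is flanked by C3–OMe and C5–ring B, C2 and C6 carry hydrogen, and C1 carries the side chain. C3–C4–C5 is therefore the skeleton of a 1-aryl-3-methoxyacetone, and C2–C1–C6 that of a 2-substituted malonaldehyde.

## Retrosynthesis

**Protecting groups.** Target 37 is traced to biaryl 35, in which the phenols of rings A, B and D are benzyl ethers and the C3 hydroxyl of lactone 2 is a benzyloxymethyl (BOM) ether. Only O–CH2 bonds are cut, and all four groups fall in one neutral hydrogenolysis, so the free phenols appear only at the end. The forward step must leave the biaryl and the lactones alone.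

**Ring C (key cut).** In 35 the C5–C6 and C2–C3 bonds of ring C are cut. This gives ketone 20, which is lactone 1 with a 3-methoxy-2-oxopropyl group on C5 of ring B, and enaminal 33, which is lactone 2 with a 3-(dimethylamino)-2-formylprop-2-enyl group on C4. The neighbouring cut, the biaryl bond itself, would need both elaborated lactones halogenated or metallated next to a protected phenol, plus a metal-catalysed coupling of two hindered ortho-oxygenated partners. The annulation instead makes ring C with its hydroxyl free, ortho to ring B by necessity, and joins two separately purified, stereodefined halves. The forward reaction must favour cross- over self-condensation of 20 and must tolerate two lactones under alkoxide.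

**Enaminal arm.** 33 is traced through aldehyde 32 and alcohol 31 to allyl lactone 29 and its free alcohol 28. The cuts are the C=C bond to the aminomethine carbon, then functional-group changes on a three-carbon chain. An allyl group is chosen because allyl bromide is a good electrophile for the malate alkylation and is inert to enolate chemistry. The C3 hydroxyl is capped as BOM before the chain is oxidised because it sits cis to the C4 chain: it would otherwise trap the aldehyde as a six-membered lactol and could add to the enaminal.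

**Lactone 2.** 28 is cut at O1–C5 (lactonisation after reduction of a carboxyl) to dioxolanone acid 25. 25 is cut at the C3–CH2Ar bond to dioxolanone acid 24 and benzyl bromide 2. 24 is traced through diacid 23 to allyl malate 22, which is cut at the C4–allyl bond to diethyl (R)-malate 3 and allyl bromide 21. The malate supplies C2–C5 of the lactone and the C3 oxygen. Its single stereocentre controls C4 (anti alkylation of the dianion) and then, through the tert-butyl acetal, its own conversion to the quaternary centre with retention. An enolate hydroxylation of a preformed lactone would place the oxygen trans to the C4 substituent, the wrong way.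

**Lactone 1.** 20 is traced to alkene 18, a 2-(methoxymethyl)allyl group being a latent 3-methoxy-2-oxopropyl group that survives enolate alkylation. 18 is cut like 28 to dioxolanone acid 15, then to dioxolanone acid 6 and benzyl bromide 14. 6 is traced through diacid 5 and malate 4 to 3 and 2. The order of electrophiles is the reverse of lactone 2: the guaiacyl bromide goes in first (C4), the ring B bromide second (C3).

**Ring B bromide.** 14 is traced through alcohol 13, aldehyde 12 and phenol 11 to aryl ether 10. The C5–CH2 bond of the vanillin ring is cut by a Claisen rearrangement. 10 comes from chloride 9, made from vanillin 7 and 3-chloro-2-(chloromethyl)prop-1-ene 8. The symmetric 2-substituted allyl group makes the allylic transposition irrelevant and brings the three carbons that become C3, C4 and C5 of ring C.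

**Guaiacyl bromide.** 2 comes in one step from commercial alcohol 1 and serves both lactones.

## Roads not taken

**Alternative 1:** Both C3–O bonds are cut and each tertiary alcohol is traced to an epoxide.
- Forward step: twofold Sharpless epoxidation (Ti(OiPr)4, D-(−)-diethyl tartrate, tBuOOH) of both (E)-2-(arylmethylene) allylic alcohol units on a preformed biaryl, giving the bis(2,3-epoxy alcohol) A1.
- Merits: the stereodefining reaction is among the best understood catalytic asymmetric reactions, and the biaryl can be made early on simple arenes by standard coupling. In both respects it stands on firmer ground than the annulation chosen here.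
- Weak points: it sets only C3, so both C4 centres need another chirality source and sit next to the reacting alkene, where matched and mismatched induction must be faced. The 2-substituent is branched, which slows the epoxidation. Aryl epoxides with para oxygen are labile, hence the four aryl mesylates, whose removal at the end is harsh. After A1 each half still needs reductive benzylic opening, oxidation of a primary alcohol next to the tertiary one, desilylation and lactonisation. Any imperfection is squared because the step runs twice on one molecule.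
- Against this the chosen plan sets one chiral-pool source per lactone, separate purification of each half, and a key step that creates no stereocentre.

**Alternative 2:** The C3–C4 bond of each lactone is cut.
- Forward step: both α-benzyloxy ester groups are enolised (LiN(SiMe3)2, Me3SiCl) and rearrange through chelate-controlled chair Ireland–Claisen transition states to the bis(γ,δ-unsaturated acid) A2, with an (E)-propenyl group as masked C5.
- Merits: one pericyclic event per lactone forms the C3–C4 bond and both centres, including the quaternary one, and the tertiary oxygen already carries a benzyl group that leaves in the final hydrogenolysis. In bond-forming economy per step it is better than the chosen plan.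
- Weak points: the geometry of a fully substituted α-alkoxy ketene acetal rests entirely on chelation. Two enantiopure secondary allylic alcohols are needed. Each propenyl group must then be cleaved next to electron-rich arenes, reduced and lactonised. The substrate is a biaryl whose two arms differ (acid side of one unit, alcohol side of the other), so there is no symmetry benefit, and four centres are set in one flask.
- Against this the chosen plan sets stereocontrol of known sense from malate and a union step in which regiochemistry cannot vary.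

**Alternative 3:** The C4–C5 and O1–C2 bonds of both lactones are cut.
- Forward step: both aryl ketone groups are converted to silyl enol ethers (Me3SiOSO2CF3, Et3N) and hydroxymethylated with aqueous formaldehyde and Sc(OTf)3; each hydroxymethyl group opens its dioxolanone, giving the bis(4-aroyl-3-hydroxy lactone) A3.
- Merits: on paper the shortest route. It shares the dioxolanone logic for C3, and the ketone oxygens might leave in the same hydrogenolysis as the benzyl ethers.
- Weak points: C4 is left to equilibration, and the preference for aroyl cis to hydroxyl is an assumption that must hold twice. A 4-aroyl lactone is a β-acyloxy ketone and can open by E1cB. The hydroxymethyl ketone can lose formaldehyde by retro-aldol reaction. Deoxygenation of two aryl ketones needs acidic hydrogenolysis that puts the tertiary alcohols at risk.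
- The chosen plan is longer but sets C4 kinetically by an alkylation of established sense.

Key step: step 23

## Route

Assumption: the biaryl axis of 35–37 has only two ortho substituents and is taken to rotate freely, so no axial descriptor is assigned.

Step 1
Reactants: 1 4-(benzyloxy)-3-methoxybenzyl alcohol
Product: 2 4-(benzyloxy)-3-methoxybenzyl bromide
Conditions: PBr3 (0.4 equiv), Et2O, 0 °C
Reagents that add atoms: phosphorus tribromide, BrP(Br)Br
Why: Standard conversion of an electron-rich benzylic alcohol to its bromide by SN2 displacement on the phosphite ester; the labile bromide is used without storage.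

Step 2
Reactants: 3 diethyl (R)-malate; 2 4-(benzyloxy)-3-methoxybenzyl bromide
Product: 4 diethyl (2R,3S)-3-[4-(benzyloxy)-3-methoxybenzyl]-2-hydroxysuccinate
Conditions: LiN(iPr)2 (2.2 equiv), THF, −78 → −20 °C; 2, −78 → −10 °C; aq. NH4Cl
Reagents that add atoms: none
Why: Fráter–Seebach alkylation: the chelated alkoxide–enolate dianion is attacked anti to the C2 oxygen, so the (R)-carbinol sets the new centre as 3S (future C4 of lactone 1). The minor syn epimer should be removable by chromatography here or by crystallisation of 6.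

Step 3
Reactants: 4 diethyl (2R,3S)-3-[4-(benzyloxy)-3-methoxybenzyl]-2-hydroxysuccinate
Product: 5 (2R,3S)-3-[4-(benzyloxy)-3-methoxybenzyl]-2-hydroxysuccinic acid
Conditions: KOH, MeOH/H2O, rt; then aq. HCl
Reagents that add atoms: potassium hydroxide, [K+].[OH-]
Why: Plain ester saponification; the dicarboxylate is not enolised by aqueous hydroxide at room temperature, so both centres are kept.

Step 4
Reactants: 5 (2R,3S)-3-[4-(benzyloxy)-3-methoxybenzyl]-2-hydroxysuccinic acid
Product: 6 (2S)-3-[4-(benzyloxy)-3-methoxyphenyl]-2-[(2R,4R)-2-tert-butyl-5-oxo-1,3-dioxolan-4-yl]propanoic acid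
Conditions: tBuCHO, TsOH·H2O (cat.), H2SO4 (cat.), CH2Cl2/pentane, reflux, water separator
Reagents that add atoms: pivaldehyde, CC(C)(C)C=O
Why: Seebach acetalisation: the α-hydroxy acid closes the five-membered dioxolanone in preference to the six-membered ring through the β-carboxyl, and acid equilibration places tert-butyl cis to the side chain (acetal centre 2R). The acid should crystallise free of minor isomers.

Step 5
Reactants: 7 vanillin; 8 3-chloro-2-(chloromethyl)prop-1-ene
Product: 9 4-{[2-(chloromethyl)prop-2-en-1-yl]oxy}-3-methoxybenzaldehyde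
Conditions: K2CO3, 8 (3 equiv), DMF, 60 °C
Reagents that add atoms: none
Why: Williamson ether synthesis on the phenoxide; the excess of the symmetrical dichloride suppresses double arylation.

Step 6
Reactants: 9 4-{[2-(chloromethyl)prop-2-en-1-yl]oxy}-3-methoxybenzaldehyde
Product: 10 3-methoxy-4-{[2-(methoxymethyl)prop-2-en-1-yl]oxy}benzaldehyde
Conditions: NaOMe, MeOH, 50 °C
Reagents that add atoms: sodium methoxide, C[O-].[Na+]
Why: SN2 displacement of the allylic chloride by methoxide (SN2' displacement of chloride gives the same product); the aldehyde has no α-hydrogen and is only reversibly converted to its hemiacetal.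

Step 7
Reactants: 10 3-methoxy-4-{[2-(methoxymethyl)prop-2-en-1-yl]oxy}benzaldehyde
Product: 11 4-hydroxy-3-methoxy-5-[2-(methoxymethyl)prop-2-en-1-yl]benzaldehyde
Conditions: N,N-diethylaniline, 190 °C
Reagents that add atoms: none
Why: Aromatic Claisen rearrangement to the only free ortho position; the 2-substituted allyl group is symmetric about its central carbon, so the allylic transposition returns the same substituent. The amine solvent keeps the medium non-acidic so the o-allylphenol does not cyclise to a dihydrobenzofuran.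

Step 8
Reactants: 11 4-hydroxy-3-methoxy-5-[2-(methoxymethyl)prop-2-en-1-yl]benzaldehyde
Product: 12 4-(benzyloxy)-3-methoxy-5-[2-(methoxymethyl)prop-2-en-1-yl]benzaldehyde
Conditions: BnBr, K2CO3, DMF, rt
Reagents that add atoms: benzyl bromide, BrCc1ccccc1
Why: Williamson benzylation of the hindered phenol; the benzyl ether later keeps the ortho oxygen from attacking the ketone side chain.

Step 9
Reactants: 12 4-(benzyloxy)-3-methoxy-5-[2-(methoxymethyl)prop-2-en-1-yl]benzaldehyde
Product: 13 {4-(benzyloxy)-3-methoxy-5-[2-(methoxymethyl)prop-2-en-1-yl]phenyl}methanol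
Conditions: NaBH4, MeOH/THF, 0 °C
Reagents that add atoms: none
Why: Borohydride reduction of the aldehyde; the alkene and ethers are inert.

Step 10
Reactants: 13 {4-(benzyloxy)-3-methoxy-5-[2-(methoxymethyl)prop-2-en-1-yl]phenyl}methanol
Product: 14 2-(benzyloxy)-5-(bromomethyl)-1-methoxy-3-[2-(methoxymethyl)prop-2-en-1-yl]benzene
Conditions: CBr4, PPh3, CH2Cl2, 0 °C
Reagents that add atoms: carbon tetrabromide, BrC(Br)(Br)Br
Why: Appel bromination under neutral conditions, chosen so that no HBr adds to the 1,1-disubstituted alkene.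

Step 11
Reactants: 6 (2S)-3-[4-(benzyloxy)-3-methoxyphenyl]-2-[(2R,4R)-2-tert-butyl-5-oxo-1,3-dioxolan-4-yl]propanoic acid; 14 ring B benzyl bromide
Product: 15 (2S)-3-[4-(benzyloxy)-3-methoxyphenyl]-2-[(2R,4R)-4-{4-(benzyloxy)-3-methoxy-5-[2-(methoxymethyl)prop-2-en-1-yl]benzyl}-2-tert-butyl-5-oxo-1,3-dioxolan-4-yl]propanoic acid
Conditions: LiN(SiMe3)2 (2.2 equiv), THF, −78 °C; 14, −78 → −40 °C; aq. citric acid
Reagents that add atoms: none
Why: Self-regeneration of stereocentres: the carboxylate–enolate dianion is planar at the former carbinol carbon, and the bromide enters anti to tert-butyl, where hydrogen was. The quaternary centre (future C3 of lactone 1) therefore forms with retention, trans to the C4 benzyl group; the carboxylate protects its own α-hydrogen.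

Step 12
Reactants: 15 alkylated dioxolanone acid of the lactone 1 series
Product: 18 (3R,4R)-3-{4-(benzyloxy)-3-methoxy-5-[2-(methoxymethyl)prop-2-en-1-yl]benzyl}-4-[4-(benzyloxy)-3-methoxybenzyl]-3-hydroxyoxolan-2-one, via isobutyl carbonic mixed anhydride 16 (not isolated), via hydroxymethyl dioxolanone 17 (not isolated)
Conditions: iBuOCOCl, N-methylmorpholine, THF, −15 °C; NaBH4, H2O, −15 → 0 °C; then TsOH·H2O (cat.), CH2Cl2, rt
Reagents that add atoms: none
Why: Mixed-anhydride reduction: the carboxyl is activated as the carbonic anhydride and reduced by borohydride in the cold, which spares the alkene (borane would not) and, being brief, should spare the hindered dioxolanone. The new primary hydroxyl then attacks the dioxolanone carbonyl under acid, closing the γ-lactone and releasing pivaldehyde without touching either stereocentre.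

Step 13
Reactants: 18 lactone 1 with the 2-(methoxymethyl)allyl group on ring B
Product: 20 (3R,4R)-3-[4-(benzyloxy)-3-methoxy-5-(3-methoxy-2-oxopropyl)benzyl]-4-[4-(benzyloxy)-3-methoxybenzyl]-3-hydroxyoxolan-2-one, via vicinal diol 19 (not isolated)
Conditions: OsO4 (2 mol %), NaIO4, 2,6-lutidine, dioxane/H2O, rt
Reagents that add atoms: osmium tetroxide, O=[Os](=O)(=O)=O; sodium periodate, [Na+].[O-]I(=O)(=O)=O
Why: Lemieux–Johnson cleavage: catalytic osmylation of the only alkene and periodate cleavage of the diol give the methoxymethyl ketone and formaldehyde. The lactone, tertiary alcohol and benzyl ethers are inert, and the arenes are not exposed to ozone.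

Step 14
Reactants: 3 diethyl (R)-malate; 21 allyl bromide
Product: 22 diethyl (2R,3S)-2-hydroxy-3-(prop-2-en-1-yl)succinate
Conditions: LiN(iPr)2 (2.1 equiv), THF, −78 → −20 °C; 21, −78 → −5 °C; aq. NH4Cl
Reagents that add atoms: none
Why: Fráter–Seebach alkylation as in step 2; anti attack on the chelated dianion sets 3S, the future C4 of lactone 2.

Step 15
Reactants: 22 diethyl (2R,3S)-2-hydroxy-3-(prop-2-en-1-yl)succinate
Product: 23 (2R,3S)-2-hydroxy-3-(prop-2-en-1-yl)succinic acid
Conditions: KOH, MeOH/H2O, rt; then aq. HCl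
Reagents that add atoms: potassium hydroxide, [K+].[OH-]
Why: Ester saponification without risk to the stereocentres.

Step 16
Reactants: 23 (2R,3S)-2-hydroxy-3-(prop-2-en-1-yl)succinic acid
Product: 24 (2S)-2-[(2R,4R)-2-tert-butyl-5-oxo-1,3-dioxolan-4-yl]pent-4-enoic acid
Conditions: tBuCHO, TsOH·H2O (cat.), H2SO4 (cat.), pentane, reflux, water separator
Reagents that add atoms: pivaldehyde, CC(C)(C)C=O
Why: Seebach acetalisation as in step 4, giving the cis-dioxolanone under thermodynamic control.

Step 17
Reactants: 24 (2S)-2-[(2R,4R)-2-tert-butyl-5-oxo-1,3-dioxolan-4-yl]pent-4-enoic acid; 2 4-(benzyloxy)-3-methoxybenzyl bromide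
Product: 25 (2S)-2-{(2R,4R)-4-[4-(benzyloxy)-3-methoxybenzyl]-2-tert-butyl-5-oxo-1,3-dioxolan-4-yl}pent-4-enoic acid
Conditions: LiN(SiMe3)2 (2.2 equiv), THF, −78 °C; 2, −78 → −40 °C; aq. citric acid
Reagents that add atoms: none
Why: Self-regeneration of stereocentres as in step 11: alkylation anti to tert-butyl forms the quaternary centre (future C3 of lactone 2) with retention, trans to the allyl group.

Step 18
Reactants: 25 alkylated dioxolanone acid of the lactone 2 series
Product: 28 (3R,4R)-3-[4-(benzyloxy)-3-methoxybenzyl]-3-hydroxy-4-(prop-2-en-1-yl)oxolan-2-one, via isobutyl carbonic mixed anhydride 26 (not isolated), via hydroxymethyl dioxolanone 27 (not isolated)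
Conditions: iBuOCOCl, N-methylmorpholine, THF, −15 °C; NaBH4, H2O, −15 → 0 °C; then TsOH·H2O (cat.), CH2Cl2, rt
Reagents that add atoms: none
Why: Mixed-anhydride reduction and acid lactonisation as in step 12; the terminal alkene is kept for the later hydroboration and the tertiary hydroxyl emerges as the only free hydroxyl.

Step 19
Reactants: 28 (3R,4R)-3-[4-(benzyloxy)-3-methoxybenzyl]-3-hydroxy-4-(prop-2-en-1-yl)oxolan-2-one
Product: 29 (3R,4R)-3-[4-(benzyloxy)-3-methoxybenzyl]-3-[(benzyloxy)methoxy]-4-(prop-2-en-1-yl)oxolan-2-one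
Conditions: BnOCH2Cl, iPr2NEt, nBu4NI (cat.), ClCH2CH2Cl, 60 °C
Reagents that add atoms: benzyl chloromethyl ether, ClCOCc1ccccc1
Why: Alkylation of the hindered tertiary alcohol with a reactive chloromethyl ether under iodide catalysis. The BOM acetal stops the hydroxyl, which is cis to the C4 chain, from forming a lactol with the aldehyde of 32 or adding to the enaminal of 33, and it leaves with the benzyl ethers in step 24.

Step 20
Reactants: 29 BOM-protected allyl lactone
Product: 31 (3R,4R)-3-[4-(benzyloxy)-3-methoxybenzyl]-3-[(benzyloxy)methoxy]-4-(3-hydroxypropyl)oxolan-2-one, via B-alkyl-9-BBN adduct 30 (not isolated)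
Conditions: 9-BBN, THF, 0 °C → rt; NaBO3·4H2O, H2O, rt
Reagents that add atoms: sodium perborate, [Na+].[O-]OB=O
Why: Anti-Markovnikov hydroboration of the terminal alkene with a bulky borane that does not reduce lactones at room temperature; perborate oxidises the C–B bond under near-neutral conditions that spare the lactone.

Step 21
Reactants: 31 primary alcohol of the lactone 2 series
Product: 32 3-{(3R,4R)-4-[4-(benzyloxy)-3-methoxybenzyl]-4-[(benzyloxy)methoxy]-5-oxooxolan-3-yl}propanal
Conditions: Dess–Martin periodinane, NaHCO3, CH2Cl2, 0 °C → rt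
Reagents that add atoms: none
Why: Periodinane oxidation of a primary alcohol stops at the aldehyde; with the tertiary oxygen capped, no lactol forms that could be oxidised further.

Step 22
Reactants: 32 aldehyde of the lactone 2 series
Product: 33 (2E)-2-({(3R,4R)-4-[4-(benzyloxy)-3-methoxybenzyl]-4-[(benzyloxy)methoxy]-5-oxooxolan-3-yl}methyl)-3-(dimethylamino)prop-2-enal
Conditions: tBuOCH(NMe2)2, toluene, 70 °C
Reagents that add atoms: tert-butoxybis(dimethylamino)methane, CN(C)C(OC(C)(C)C)N(C)C
Why: Aminomethylenation with Bredereck's reagent: the reagent ionises to tert-butoxide and a formamidinium ion, the aldehyde enolate adds to the latter, and loss of dimethylamine gives the vinylogous formamide. The only acidic C–H in the molecule is the aldehyde α-methylene.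

Step 23
Reactants: 20 lactone 1 methoxy ketone; 33 lactone 2 enaminal
Product: 35 (3R,4R)-3-{[2-(benzyloxy)-2'-hydroxy-3,3'-dimethoxy-5'-({(3R,4R)-4-[4-(benzyloxy)-3-methoxybenzyl]-4-[(benzyloxy)methoxy]-5-oxooxolan-3-yl}methyl)biphenyl-5-yl]methyl}-4-[4-(benzyloxy)-3-methoxybenzyl]-3-hydroxyoxolan-2-one, via aminodienone 34 (not isolated)
Conditions: KOtBu (3 equiv), THF, −20 → 45 °C, 20 added slowly to 33 and base; then AcOH, 50 °C
Reagents that add atoms: none
Why: Proposed new method: the potassium enolate of 20, formed preferentially at the doubly activated benzylic α-carbon, adds to the formyl group of 33 and loses hydroxide with the push of the enamine nitrogen to give the 5-(dimethylamino)pentadienone 34. Deprotonation at the methoxy-bearing α'-carbon then gives a trienolate whose terminal carbon attacks the aminomethine carbon (6-endo-trig addition–elimination, equivalent to a disrotatory 6π-electrocyclisation); dimethylamine, which sits β to the carbonyl, is lost by E1cB whereas the α-methoxy group cannot leave, and the ring aromatises to the phenoxide of 35. The closest known reaction types are the base-mediated [3+3] condensations of 1,3-disubstituted acetones with nitromalonaldehyde or vinamidinium salts to 2,6-disubstituted phenols and the aminodienone benzannulation of Jutz; new here are the unsymmetrical α-aryl α'-methoxy ketone and a 2-alkyl enaminal bearing a lactone. Ring C closes by forming C5–C6 and C2–C3; no stereocentre is created, and the four existing ones are safe because C3 of each lactone is quaternary and C4–H is not acidic. Regiochemistry cannot vary: both α-carbons of the ketone must enter the ring and the three-carbon partner is symmetric about its central carbon, so ring B ends ortho to the new hydroxyl with the methoxy group on the other side, whichever bond forms first. The selectivity needed is cross- over self-condensation of 20, which slow addition of 20 to 33 and base and the higher acidity of its benzylic methylene should secure. Closing the ring under base avoids O-cyclisation to a pyrylium ion; acetic acid only protonates the phenoxide and re-closes any lactone opened by the hydroxide released. The BOM ether keeps the C3 oxygen of lactone 2 away from the enaminal.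

Step 24
Reactants: 35 tri-O-benzyl O-BOM biaryl
Product: 37 (3R,4R)-3-{[2,2'-dihydroxy-3,3'-dimethoxy-5'-({(3R,4R)-4-hydroxy-4-(4-hydroxy-3-methoxybenzyl)-5-oxooxolan-3-yl}methyl)biphenyl-5-yl]methyl}-3-hydroxy-4-(4-hydroxy-3-methoxybenzyl)oxolan-2-one, via hemiformal 36 (not isolated)
Conditions: H2 (1 atm), Pd/C, EtOAc/MeOH, rt
Reagents that add atoms: none
Why: Hydrogenolysis of the three aryl benzyl ethers and of the benzyl group of the BOM acetal; the resulting hemiformal loses formaldehyde spontaneously. The lactones, tertiary alcohols and biaryl are inert under these neutral conditions.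

## Compound list

1 | 4-(benzyloxy)-3-methoxybenzyl alcohol | COc1cc(CO)ccc1OCc1ccccc1 | starting material
2 | 4-(benzyloxy)-3-methoxybenzyl bromide | COc1cc(CBr)ccc1OCc1ccccc1 | intermediate
3 | diethyl (R)-malate | CCOC(=O)C[C@@H](O)C(=O)OCC | starting material
4 | diethyl (2R,3S)-3-[4-(benzyloxy)-3-methoxybenzyl]-2-hydroxysuccinate | CCOC(=O)[C@H](O)[C@H](Cc1ccc(OCc2ccccc2)c(OC)c1)C(=O)OCC | intermediate
5 | (2R,3S)-3-[4-(benzyloxy)-3-methoxybenzyl]-2-hydroxysuccinic acid | OC(=O)[C@H](O)[C@H](Cc1ccc(OCc2ccccc2)c(OC)c1)C(=O)O | intermediate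
6 | (2S)-3-[4-(benzyloxy)-3-methoxyphenyl]-2-[(2R,4R)-2-tert-butyl-5-oxo-1,3-dioxolan-4-yl]propanoic acid (cis-dioxolanone) | O=C1O[C@H](C(C)(C)C)O[C@@H]1[C@H](Cc2ccc(OCc3ccccc3)c(OC)c2)C(=O)O | intermediate
7 | vanillin | COc1cc(C=O)ccc1O | starting material
8 | 3-chloro-2-(chloromethyl)prop-1-ene | C=C(CCl)CCl | starting material
9 | 4-{[2-(chloromethyl)prop-2-en-1-yl]oxy}-3-methoxybenzaldehyde | COc1cc(C=O)ccc1OCC(=C)CCl | intermediate
10 | 3-methoxy-4-{[2-(methoxymethyl)prop-2-en-1-yl]oxy}benzaldehyde | COc1cc(C=O)ccc1OCC(=C)COC | intermediate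
11 | 4-hydroxy-3-methoxy-5-[2-(methoxymethyl)prop-2-en-1-yl]benzaldehyde | COc1cc(C=O)cc(CC(=C)COC)c1O | intermediate
12 | 4-(benzyloxy)-3-methoxy-5-[2-(methoxymethyl)prop-2-en-1-yl]benzaldehyde | COc1cc(C=O)cc(CC(=C)COC)c1OCc1ccccc1 | intermediate
13 | {4-(benzyloxy)-3-methoxy-5-[2-(methoxymethyl)prop-2-en-1-yl]phenyl}methanol | COc1cc(CO)cc(CC(=C)COC)c1OCc1ccccc1 | intermediate
14 | 2-(benzyloxy)-5-(bromomethyl)-1-methoxy-3-[2-(methoxymethyl)prop-2-en-1-yl]benzene | COc1cc(CBr)cc(CC(=C)COC)c1OCc1ccccc1 | intermediate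
15 | (2S)-3-[4-(benzyloxy)-3-methoxyphenyl]-2-[(2R,4R)-4-{4-(benzyloxy)-3-methoxy-5-[2-(methoxymethyl)prop-2-en-1-yl]benzyl}-2-tert-butyl-5-oxo-1,3-dioxolan-4-yl]propanoic acid | O=C1O[C@H](C(C)(C)C)O[C@]1(Cc2cc(OC)c(OCc3ccccc3)c(CC(=C)COC)c2)[C@H](Cc2ccc(OCc3ccccc3)c(OC)c2)C(=O)O | intermediate
16 | isobutyl carbonic mixed anhydride of 15 | O=C1O[C@H](C(C)(C)C)O[C@]1(Cc2cc(OC)c(OCc3ccccc3)c(CC(=C)COC)c2)[C@H](Cc2ccc(OCc3ccccc3)c(OC)c2)C(=O)OC(=O)OCC(C)C | intermediate (not isolated)
17 | (2R,5R)-5-{4-(benzyloxy)-3-methoxy-5-[2-(methoxymethyl)prop-2-en-1-yl]benzyl}-5-{(2R)-1-[4-(benzyloxy)-3-methoxyphenyl]-3-hydroxypropan-2-yl}-2-tert-butyl-1,3-dioxolan-4-one | O=C1O[C@H](C(C)(C)C)O[C@]1(Cc2cc(OC)c(OCc3ccccc3)c(CC(=C)COC)c2)[C@H](Cc2ccc(OCc3ccccc3)c(OC)c2)CO | intermediate (not isolated)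
18 | (3R,4R)-3-{4-(benzyloxy)-3-methoxy-5-[2-(methoxymethyl)prop-2-en-1-yl]benzyl}-4-[4-(benzyloxy)-3-methoxybenzyl]-3-hydroxyoxolan-2-one | COc1cc(C[C@@H]2COC(=O)[C@@]2(O)Cc2cc(OC)c(OCc3ccccc3)c(CC(=C)COC)c2)ccc1OCc1ccccc1 | intermediate
19 | (3R,4R)-3-{4-(benzyloxy)-3-[2,3-dihydroxy-2-(methoxymethyl)propyl]-5-methoxybenzyl}-4-[4-(benzyloxy)-3-methoxybenzyl]-3-hydroxyoxolan-2-one (both epimers at the new carbinol) | COc1cc(C[C@@H]2COC(=O)[C@@]2(O)Cc2cc(OC)c(OCc3ccccc3)c(CC(O)(CO)COC)c2)ccc1OCc1ccccc1 | intermediate (not isolated)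
20 | (3R,4R)-3-[4-(benzyloxy)-3-methoxy-5-(3-methoxy-2-oxopropyl)benzyl]-4-[4-(benzyloxy)-3-methoxybenzyl]-3-hydroxyoxolan-2-one | COc1cc(C[C@@H]2COC(=O)[C@@]2(O)Cc2cc(OC)c(OCc3ccccc3)c(CC(=O)COC)c2)ccc1OCc1ccccc1 | intermediate
21 | allyl bromide | C=CCBr | starting material
22 | diethyl (2R,3S)-2-hydroxy-3-(prop-2-en-1-yl)succinate | CCOC(=O)[C@H](O)[C@H](CC=C)C(=O)OCC | intermediate
23 | (2R,3S)-2-hydroxy-3-(prop-2-en-1-yl)succinic acid | OC(=O)[C@H](O)[C@H](CC=C)C(=O)O | intermediate
24 | (2S)-2-[(2R,4R)-2-tert-butyl-5-oxo-1,3-dioxolan-4-yl]pent-4-enoic acid (cis-dioxolanone) | O=C1O[C@H](C(C)(C)C)O[C@@H]1[C@H](CC=C)C(=O)O | intermediate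
25 | (2S)-2-{(2R,4R)-4-[4-(benzyloxy)-3-methoxybenzyl]-2-tert-butyl-5-oxo-1,3-dioxolan-4-yl}pent-4-enoic acid | O=C1O[C@H](C(C)(C)C)O[C@]1(Cc2ccc(OCc3ccccc3)c(OC)c2)[C@H](CC=C)C(=O)O | intermediate
26 | isobutyl carbonic mixed anhydride of 25 | O=C1O[C@H](C(C)(C)C)O[C@]1(Cc2ccc(OCc3ccccc3)c(OC)c2)[C@H](CC=C)C(=O)OC(=O)OCC(C)C | intermediate (not isolated)
27 | (2R,5R)-5-[4-(benzyloxy)-3-methoxybenzyl]-2-tert-butyl-5-[(2R)-1-hydroxypent-4-en-2-yl]-1,3-dioxolan-4-one | O=C1O[C@H](C(C)(C)C)O[C@]1(Cc2ccc(OCc3ccccc3)c(OC)c2)[C@H](CC=C)CO | intermediate (not isolated)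
28 | (3R,4R)-3-[4-(benzyloxy)-3-methoxybenzyl]-3-hydroxy-4-(prop-2-en-1-yl)oxolan-2-one | C=CC[C@@H]1COC(=O)[C@@]1(O)Cc1ccc(OCc2ccccc2)c(OC)c1 | intermediate
29 | (3R,4R)-3-[4-(benzyloxy)-3-methoxybenzyl]-3-[(benzyloxy)methoxy]-4-(prop-2-en-1-yl)oxolan-2-one | C=CC[C@@H]1COC(=O)[C@@]1(OCOCc1ccccc1)Cc1ccc(OCc2ccccc2)c(OC)c1 | intermediate
30 | 9-(3-{(3R,4R)-4-[4-(benzyloxy)-3-methoxybenzyl]-4-[(benzyloxy)methoxy]-5-oxooxolan-3-yl}propyl)-9-borabicyclo[3.3.1]nonane | B1(CCC[C@@H]2COC(=O)[C@@]2(OCOCc2ccccc2)Cc2ccc(OCc3ccccc3)c(OC)c2)C2CCCC1CCC2 | intermediate (not isolated)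
31 | (3R,4R)-3-[4-(benzyloxy)-3-methoxybenzyl]-3-[(benzyloxy)methoxy]-4-(3-hydroxypropyl)oxolan-2-one | OCCC[C@@H]1COC(=O)[C@@]1(OCOCc1ccccc1)Cc1ccc(OCc2ccccc2)c(OC)c1 | intermediate
32 | 3-{(3R,4R)-4-[4-(benzyloxy)-3-methoxybenzyl]-4-[(benzyloxy)methoxy]-5-oxooxolan-3-yl}propanal | O=CCC[C@@H]1COC(=O)[C@@]1(OCOCc1ccccc1)Cc1ccc(OCc2ccccc2)c(OC)c1 | intermediate
33 | (2E)-2-({(3R,4R)-4-[4-(benzyloxy)-3-methoxybenzyl]-4-[(benzyloxy)methoxy]-5-oxooxolan-3-yl}methyl)-3-(dimethylamino)prop-2-enal | CN(C)/C=C(/C=O)C[C@@H]1COC(=O)[C@@]1(OCOCc1ccccc1)Cc1ccc(OCc2ccccc2)c(OC)c1 | intermediate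
34 | aminodienone: 6-(dimethylamino)-1-methoxyhexa-3,5-dien-2-one carrying at C3 ring B of 20 (with lactone 1) and at C5 the (lactone 2)methyl group of 33; alkene geometries not fixed | COCC(=O)C(=CC(=CN(C)C)C[C@@H]1COC(=O)[C@@]1(OCOCc1ccccc1)Cc1ccc(OCc2ccccc2)c(OC)c1)c1cc(C[C@]2(O)C(=O)OC[C@H]2Cc2ccc(OCc3ccccc3)c(OC)c2)cc(OC)c1OCc1ccccc1 | intermediate (not isolated)
35 | (3R,4R)-3-{[2-(benzyloxy)-2'-hydroxy-3,3'-dimethoxy-5'-({(3R,4R)-4-[4-(benzyloxy)-3-methoxybenzyl]-4-[(benzyloxy)methoxy]-5-oxooxolan-3-yl}methyl)biphenyl-5-yl]methyl}-4-[4-(benzyloxy)-3-methoxybenzyl]-3-hydroxyoxolan-2-one | COc1cc(C[C@@H]2COC(=O)[C@@]2(O)Cc2cc(OC)c(OCc5ccccc5)c(-c3cc(C[C@@H]4COC(=O)[C@@]4(OCOCc7ccccc7)Cc4ccc(OCc6ccccc6)c(OC)c4)cc(OC)c3O)c2)ccc1OCc1ccccc1 | intermediate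
36 | hemiformal of the target at the C3 oxygen of lactone 2 (O–CH2–OH) | COc1cc(C[C@@H]2COC(=O)[C@@]2(O)Cc2cc(OC)c(O)c(-c3cc(C[C@@H]4COC(=O)[C@@]4(OCO)Cc4ccc(O)c(OC)c4)cc(OC)c3O)c2)ccc1O | intermediate (not isolated)
37 | (3R,4R)-3-{[2,2'-dihydroxy-3,3'-dimethoxy-5'-({(3R,4R)-4-hydroxy-4-(4-hydroxy-3-methoxybenzyl)-5-oxooxolan-3-yl}methyl)biphenyl-5-yl]methyl}-3-hydroxy-4-(4-hydroxy-3-methoxybenzyl)oxolan-2-one | COc1cc(C[C@@H]2COC(=O)[C@@]2(O)Cc2cc(OC)c(O)c(-c3cc(C[C@@H]4COC(=O)[C@@]4(O)Cc4ccc(O)c(OC)c4)cc(OC)c3O)c2)ccc1O | target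

## Step count and risks

Total step count: 24. Longest linear sequence: 11 steps (steps 5–13, 23, 24 from vanillin; equally steps 14–24 from diethyl (R)-malate).

**Step 23 (key step, proposed new method).** The most likely failure is that the reaction stalls before or at aminodienone 34 while 20 condenses with itself, because the formyl group of a vinylogous formamide is a weak electrophile. O-cyclisation of 34 is a second possibility if the medium turns acidic too early.

The fallback forms the biaryl bond by Suzuki–Miyaura coupling. It sets out from 6 (lactone 1 half) and from 3 (lactone 2 half) and returns to the route at 37.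
- Shared bromide: 5-bromovanillin F1 is benzylated (BnBr, K2CO3) to 4-(benzyloxy)-3-bromo-5-methoxybenzaldehyde F2, reduced (NaBH4) to [4-(benzyloxy)-3-bromo-5-methoxyphenyl]methanol F3 and brominated (PBr3) to 2-(benzyloxy)-1-bromo-5-(bromomethyl)-3-methoxybenzene F4.
- Lactone 1 half: the dianion of 6 is alkylated with F4 as in step 11 to the bromoaryl dioxolanone acid F5. BH3·SMe2, usable here because no alkene is present, reduces the acid to the hydroxymethyl dioxolanone F6, which lactonises with TsOH to the ring B bromide of lactone 1 F7.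
- Lactone 2 half: 3 is alkylated with F4 as in step 2 to the bromobenzyl malate F8, saponified to the diacid F9 and acetalised to the cis-dioxolanone acid F10. Alkylation with 2 gives the dioxolanone acid F11, BH3·SMe2 gives the hydroxymethyl dioxolanone F12, and TsOH gives the ring C bromide of lactone 2 F13. Borylation (B2pin2, PdCl2(dppf), KOAc, dioxane) gives the pinacol boronate F14.
- Union: coupling of F7 with F14 (Pd(OAc)2, SPhos, K3PO4, toluene/H2O, then acidification to re-close any opened lactone) should give the tetra-O-benzyl ether of the target F15, and hydrogenolysis (H2, Pd/C) gives 37.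

**Step 12.** Hydride may attack the carbonate carbonyl of the hindered mixed anhydride and return the acid, or the dioxolanone carbonyl may be reduced, because the activated carboxyl sits on a branched carbon next to a quaternary centre.

The fallback removes the alkene before the reduction so that borane can be used. It sets out from 15 and returns at 20. Lemieux–Johnson cleavage of 15 (OsO4, NaIO4) passes through the vicinal diol acid F16 to the keto acid F17. BH3·SMe2 reduces carboxyl and ketone to the diol F18, which lactonises with TsOH to the secondary alcohol F19 (both epimers at the carbinol). Dess–Martin oxidation, to which the tertiary hydroxyl is inert, gives 20.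

**Step 18.** The same loss of chemoselectivity in the hydride reduction may occur as in step 12.

The fallback lets borane do both jobs. It sets out from 25 and returns at 31. Excess BH3·THF reduces the acid and hydroborates the allyl group; perborate oxidation gives the dioxolanone diol F20, and TsOH gives the diol lactone F21. The primary hydroxyl is silylated (tBuMe2SiCl, imidazole) to the silyl ether F22, the tertiary hydroxyl is protected (BnOCH2Cl, iPr2NEt) to the BOM silyl ether F23, and Bu4NF gives 31.

**Step 22.** Self-aldol condensation of the unbranched aldehyde under the tert-butoxide released by the reagent may outrun aminomethylenation.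

The fallback builds the malonaldehyde unit by electrophilic formylation of an enol ether. It sets out from 32 and returns at 33. Silylation (Me3SiCl, Et3N, DMF) gives the trimethylsilyl enol ether F24. Triethyl orthoformate with BF3·OEt2 at −78 °C gives the 2-substituted 3,3-diethoxypropanal F25. Dimethylamine in THF with a trace of acetic acid at 50 °C eliminates ethanol and exchanges the second ethoxy group for the amine, giving 33.

## Further compounds

F1 | step 23 | 5-bromovanillin (3-bromo-4-hydroxy-5-methoxybenzaldehyde) | COc1cc(C=O)cc(Br)c1O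
F2 | step 23 | 4-(benzyloxy)-3-bromo-5-methoxybenzaldehyde | COc1cc(C=O)cc(Br)c1OCc1ccccc1
F3 | step 23 | [4-(benzyloxy)-3-bromo-5-methoxyphenyl]methanol | COc1cc(CO)cc(Br)c1OCc1ccccc1
F4 | step 23 | 2-(benzyloxy)-1-bromo-5-(bromomethyl)-3-methoxybenzene | COc1cc(CBr)cc(Br)c1OCc1ccccc1
F5 | step 23 | (2S)-3-[4-(benzyloxy)-3-methoxyphenyl]-2-{(2R,4R)-4-[4-(benzyloxy)-3-bromo-5-methoxybenzyl]-2-tert-butyl-5-oxo-1,3-dioxolan-4-yl}propanoic acid | O=C1O[C@H](C(C)(C)C)O[C@]1(Cc2cc(OC)c(OCc3ccccc3)c(Br)c2)[C@H](Cc2ccc(OCc3ccccc3)c(OC)c2)C(=O)O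
F6 | step 23 | (2R,5R)-5-[4-(benzyloxy)-3-bromo-5-methoxybenzyl]-5-{(2R)-1-[4-(benzyloxy)-3-methoxyphenyl]-3-hydroxypropan-2-yl}-2-tert-butyl-1,3-dioxolan-4-one | O=C1O[C@H](C(C)(C)C)O[C@]1(Cc2cc(OC)c(OCc3ccccc3)c(Br)c2)[C@H](Cc2ccc(OCc3ccccc3)c(OC)c2)CO
F7 | step 23 | (3R,4R)-3-[4-(benzyloxy)-3-bromo-5-methoxybenzyl]-4-[4-(benzyloxy)-3-methoxybenzyl]-3-hydroxyoxolan-2-one | COc1cc(C[C@@H]2COC(=O)[C@@]2(O)Cc2cc(OC)c(OCc3ccccc3)c(Br)c2)ccc1OCc1ccccc1
F8 | step 23 | diethyl (2R,3S)-3-[4-(benzyloxy)-3-bromo-5-methoxybenzyl]-2-hydroxysuccinate | CCOC(=O)[C@H](O)[C@H](Cc1cc(OC)c(OCc2ccccc2)c(Br)c1)C(=O)OCC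
F9 | step 23 | (2R,3S)-3-[4-(benzyloxy)-3-bromo-5-methoxybenzyl]-2-hydroxysuccinic acid | OC(=O)[C@H](O)[C@H](Cc1cc(OC)c(OCc2ccccc2)c(Br)c1)C(=O)O
F10 | step 23 | (2S)-3-[4-(benzyloxy)-3-bromo-5-methoxyphenyl]-2-[(2R,4R)-2-tert-butyl-5-oxo-1,3-dioxolan-4-yl]propanoic acid | O=C1O[C@H](C(C)(C)C)O[C@@H]1[C@H](Cc2cc(OC)c(OCc3ccccc3)c(Br)c2)C(=O)O
F11 | step 23 | (2S)-3-[4-(benzyloxy)-3-bromo-5-methoxyphenyl]-2-{(2R,4R)-4-[4-(benzyloxy)-3-methoxybenzyl]-2-tert-butyl-5-oxo-1,3-dioxolan-4-yl}propanoic acid | O=C1O[C@H](C(C)(C)C)O[C@]1(Cc2ccc(OCc3ccccc3)c(OC)c2)[C@H](Cc2cc(OC)c(OCc3ccccc3)c(Br)c2)C(=O)O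
F12 | step 23 | (2R,5R)-5-[4-(benzyloxy)-3-methoxybenzyl]-5-{(2R)-1-[4-(benzyloxy)-3-bromo-5-methoxyphenyl]-3-hydroxypropan-2-yl}-2-tert-butyl-1,3-dioxolan-4-one | O=C1O[C@H](C(C)(C)C)O[C@]1(Cc2ccc(OCc3ccccc3)c(OC)c2)[C@H](Cc2cc(OC)c(OCc3ccccc3)c(Br)c2)CO
F13 | step 23 | (3R,4R)-4-[4-(benzyloxy)-3-bromo-5-methoxybenzyl]-3-[4-(benzyloxy)-3-methoxybenzyl]-3-hydroxyoxolan-2-one | COc1cc(C[C@@H]2COC(=O)[C@@]2(O)Cc2ccc(OCc3ccccc3)c(OC)c2)cc(Br)c1OCc1ccccc1
F14 | step 23 | (3R,4R)-4-[4-(benzyloxy)-3-methoxy-5-(4,4,5,5-tetramethyl-1,3,2-dioxaborolan-2-yl)benzyl]-3-[4-(benzyloxy)-3-methoxybenzyl]-3-hydroxyoxolan-2-one | COc1cc(C[C@@H]2COC(=O)[C@@]2(O)Cc2ccc(OCc3ccccc3)c(OC)c2)cc(B2OC(C)(C)C(C)(C)O2)c1OCc1ccccc1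
F15 | step 23 | tetra-O-benzyl ether of the target (benzyl on the phenols of rings A, B, C and D) | COc1cc(C[C@@H]2COC(=O)[C@@]2(O)Cc2cc(OC)c(OCc5ccccc5)c(-c3cc(C[C@@H]4COC(=O)[C@@]4(O)Cc4ccc(OCc6ccccc6)c(OC)c4)cc(OC)c3OCc3ccccc3)c2)ccc1OCc1ccccc1
F16 | step 12 | vicinal diol acid from 15 (2,3-dihydroxy-2-(methoxymethyl)propyl group on ring B, both epimers) | O=C1O[C@H](C(C)(C)C)O[C@]1(Cc2cc(OC)c(OCc3ccccc3)c(CC(O)(CO)COC)c2)[C@H](Cc2ccc(OCc3ccccc3)c(OC)c2)C(=O)O
F17 | step 12 | (2S)-3-[4-(benzyloxy)-3-methoxyphenyl]-2-{(2R,4R)-4-[4-(benzyloxy)-3-methoxy-5-(3-methoxy-2-oxopropyl)benzyl]-2-tert-butyl-5-oxo-1,3-dioxolan-4-yl}propanoic acid | O=C1O[C@H](C(C)(C)C)O[C@]1(Cc2cc(OC)c(OCc3ccccc3)c(CC(=O)COC)c2)[C@H](Cc2ccc(OCc3ccccc3)c(OC)c2)C(=O)O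
F18 | step 12 | (2R,5R)-5-[4-(benzyloxy)-3-(2-hydroxy-3-methoxypropyl)-5-methoxybenzyl]-5-{(2R)-1-[4-(benzyloxy)-3-methoxyphenyl]-3-hydroxypropan-2-yl}-2-tert-butyl-1,3-dioxolan-4-one (both epimers at the secondary carbinol) | O=C1O[C@H](C(C)(C)C)O[C@]1(Cc2cc(OC)c(OCc3ccccc3)c(CC(O)COC)c2)[C@H](Cc2ccc(OCc3ccccc3)c(OC)c2)CO
F19 | step 12 | (3R,4R)-3-[4-(benzyloxy)-3-(2-hydroxy-3-methoxypropyl)-5-methoxybenzyl]-4-[4-(benzyloxy)-3-methoxybenzyl]-3-hydroxyoxolan-2-one (both epimers at the secondary carbinol) | COc1cc(C[C@@H]2COC(=O)[C@@]2(O)Cc2cc(OC)c(OCc3ccccc3)c(CC(O)COC)c2)ccc1OCc1ccccc1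
F20 | step 18 | (2R,5R)-5-[4-(benzyloxy)-3-methoxybenzyl]-2-tert-butyl-5-[(2R)-1,5-dihydroxypentan-2-yl]-1,3-dioxolan-4-one | O=C1O[C@H](C(C)(C)C)O[C@]1(Cc2ccc(OCc3ccccc3)c(OC)c2)[C@H](CCCO)CO
F21 | step 18 | (3R,4R)-3-[4-(benzyloxy)-3-methoxybenzyl]-3-hydroxy-4-(3-hydroxypropyl)oxolan-2-one | OCCC[C@@H]1COC(=O)[C@@]1(O)Cc1ccc(OCc2ccccc2)c(OC)c1
F22 | step 18 | (3R,4R)-3-[4-(benzyloxy)-3-methoxybenzyl]-4-{3-[(tert-butyldimethylsilyl)oxy]propyl}-3-hydroxyoxolan-2-one | CC(C)(C)[Si](C)(C)OCCC[C@@H]1COC(=O)[C@@]1(O)Cc1ccc(OCc2ccccc2)c(OC)c1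
F23 | step 18 | (3R,4R)-3-[4-(benzyloxy)-3-methoxybenzyl]-3-[(benzyloxy)methoxy]-4-{3-[(tert-butyldimethylsilyl)oxy]propyl}oxolan-2-one | CC(C)(C)[Si](C)(C)OCCC[C@@H]1COC(=O)[C@@]1(OCOCc1ccccc1)Cc1ccc(OCc2ccccc2)c(OC)c1
F24 | step 22 | trimethylsilyl enol ether of 32 (alkene geometry not fixed) | C[Si](C)(C)OC=CC[C@@H]1COC(=O)[C@@]1(OCOCc1ccccc1)Cc1ccc(OCc2ccccc2)c(OC)c1
F25 | step 22 | 2-({(3R,4R)-4-[4-(benzyloxy)-3-methoxybenzyl]-4-[(benzyloxy)methoxy]-5-oxooxolan-3-yl}methyl)-3,3-diethoxypropanal (both epimers at C2) | CCOC(OCC)C(C=O)C[C@@H]1COC(=O)[C@@]1(OCOCc1ccccc1)Cc1ccc(OCc2ccccc2)c(OC)c1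
A1 | alternative 1 | bis(2,3-epoxy alcohol) with four aryl mesylates and two tert-butyldimethylsilyl ethers | COc1cc(C[C@H](CO[Si](C)(C)C(C)(C)C)[C@]2(CO)O[C@@H]2c2cc(OC)c(OS(C)(=O)=O)c(-c3cc(C[C@H](CO[Si](C)(C)C(C)(C)C)[C@]4(CO)O[C@@H]4c4ccc(OS(C)(=O)=O)c(OC)c4)cc(OC)c3OS(C)(=O)=O)c2)ccc1OS(C)(=O)=O
A2 | alternative 2 | bis(γ,δ-unsaturated α-benzyloxy acid) with (E)-propenyl groups and four aryl benzyl ethers | COc1cc(C[C@H](/C=C/C)[C@@](OCc5ccccc5)(C(=O)O)Cc2cc(OC)c(OCc5ccccc5)c(-c3cc(C[C@H](/C=C/C)[C@@](OCc6ccccc6)(C(=O)O)Cc4ccc(OCc6ccccc6)c(OC)c4)cc(OC)c3OCc3ccccc3)c2)ccc1OCc1ccccc1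
A3 | alternative 3 | bis(4-aroyl-3-hydroxy lactone) with four aryl benzyl ethers | COc1cc(C(=O)[C@@H]2COC(=O)[C@@]2(O)Cc2cc(OC)c(OCc5ccccc5)c(-c3cc(C(=O)[C@@H]4COC(=O)[C@@]4(O)Cc4ccc(OCc6ccccc6)c(OC)c4)cc(OC)c3OCc3ccccc3)c2)ccc1OCc1ccccc1
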